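**Retrosynthetic overview**
1. Target 16 ⇐ acetonide 15 ⇐ 11-carboxy acid 13; the carboxyl is a traceless handle removed by Barton decarboxylation.
2. Key step: Ireland–Claisen [3,3] shift of allyl ester 10 forms the C11–C12 bond and the 13(16)-methylene in one event.
3. Ester 10 ⇐ nor-acid 5 (side-chain ozonolysis of methyl trans-communate; C4, C5, C9, C10 bought) + allylic alcohol 9 (C14 bought; from the L-malic-acid-derived dioxolane 6 by α-methylenation and reduction).
4. Rings: none is built. The trans-decalin arrives intact in 1, the dioxolane in 6 and is removed last.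

Assumption: trans-communic acid (the main diterpene acid of juniper berries, a catalogue natural product) is accepted as purchasable; 6 is the commercial L-malic-acid derivative.

Labdane numbering is used throughout. "Ring configuration of 1" means 4-CO2R axial (C19), 5α-H, 9α-H, 10β-CH3. The route is a paper design; no step has been run.

**Step 1**
Reactants: 1 trans-communic acid
Product: 2 methyl trans-communate
Conditions: MeI, K2CO3, DMF, rt
Reagents that add atoms: iodomethane (CI)
Why: SN2 O-alkylation of the hindered axial carboxylate (carboxylate esterification) needs no acid, so the diene and exocyclic alkene stay in place and no stereocentre is touched.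

**Step 2**
Reactants: 2 methyl trans-communate
Product: 4 methyl 12-oxo-13,14,15,16-tetranorlabd-8(17)-en-19-oate, via side-chain ozonide 3 (not isolated)
Conditions: O3 (1.0 equiv, metered), CH2Cl2, −78 °C; then Me2S, −78 °C → rt
Reagents that add atoms: ozone ([O-][O+]=O)
Why: Criegee ozonolysis is fastest at the electron-rich trisubstituted Δ12 bond of the diene, so one equivalent should cleave it before the hindered 1,1-disubstituted Δ8(17) bond; C9 is not affected.

**Step 3**
Reactants: 4 methyl 12-oxo-13,14,15,16-tetranorlabd-8(17)-en-19-oate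
Product: 5 19-methyl hydrogen 13,14,15,16-tetranorlabd-8(17)-ene-12,19-dioate (free 12-acid)
Conditions: NaClO2, NaH2PO4, 2-methyl-2-butene, t-BuOH/H2O, rt
Reagents that add atoms: sodium chlorite ([Na+].[O-]Cl=O)
Why: Pinnick oxidation takes the aldehyde to the acid under buffered conditions, with the scavenger protecting the exocyclic alkene from HOCl.

**Step 4**
Reactants: 6 (4S)-4-(2-hydroxyethyl)-2,2-dimethyl-1,3-dioxolane
Product: 7 [(4S)-2,2-dimethyl-1,3-dioxolan-4-yl]acetaldehyde
Conditions: TEMPO (cat.), PhI(OAc)2, CH2Cl2, rt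
Reagents that add atoms: none
Why: TEMPO/BAIB (oxoammonium) oxidation of the primary alcohol stops at the aldehyde and leaves the acetonide and its stereocentre alone.

**Step 5**
Reactants: 7 [(4S)-2,2-dimethyl-1,3-dioxolan-4-yl]acetaldehyde
Product: 8 2-[(4S)-2,2-dimethyl-1,3-dioxolan-4-yl]prop-2-enal
Conditions: 37% aq. CH2O, pyrrolidine (10 mol %), EtCO2H (10 mol %), i-PrOH, 45 °C
Reagents that add atoms: formaldehyde (C=O)
Why: Organocatalytic Mannich condensation–elimination (α-methylenation of an aldehyde via its enamine) adds the carbon that becomes C12; the stereocentre is β to the carbonyl and cannot epimerise by enolisation.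

**Step 6**
Reactants: 8 2-[(4S)-2,2-dimethyl-1,3-dioxolan-4-yl]prop-2-enal
Product: 9 2-[(4S)-2,2-dimethyl-1,3-dioxolan-4-yl]prop-2-en-1-ol
Conditions: NaBH4, CeCl3·7H2O, MeOH, 0 °C
Reagents that add atoms: none
Why: Luche reduction gives clean 1,2-reduction of the enal to the 2-substituted allylic alcohol.

**Step 7**
Reactants: 5 19-methyl hydrogen 13,14,15,16-tetranorlabd-8(17)-ene-12,19-dioate; 9 2-[(4S)-2,2-dimethyl-1,3-dioxolan-4-yl]prop-2-en-1-ol
Product: 10 12-{2-[(4S)-2,2-dimethyl-1,3-dioxolan-4-yl]prop-2-en-1-yl} 19-methyl 13,14,15,16-tetranorlabd-8(17)-ene-12,19-dioate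
Conditions: DCC, DMAP (cat.), CH2Cl2, 0 °C → rt
Reagents that add atoms: none
Why: Steglich esterification joins the two chiral-pool fragments under neutral conditions that leave the C19 methyl ester, acetonide and alkenes untouched.

**Step 8**
Reactants: 10 12-{2-[(4S)-2,2-dimethyl-1,3-dioxolan-4-yl]prop-2-en-1-yl} 19-methyl 13,14,15,16-tetranorlabd-8(17)-ene-12,19-dioate
Product: 13 methyl (14S)-11-carboxy-14,15-(isopropylidenedioxy)labda-8(17),13(16)-dien-19-oate (C11 epimer mixture), via silyl ketene acetal 11 (not isolated), via trimethylsilyl ester 12 (not isolated)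
Conditions: LDA, TMSCl/Et3N, THF, −78 °C → 60 °C; then aq. citric acid (pH 4), rt
Reagents that add atoms: none
Why: The Ireland–Claisen [3,3]-sigmatropic rearrangement through a chair transition state forms the C11–C12 bond and transposes the allyl unit into the 13(16)-methylene; C14 sits on the central allyl carbon and is not involved, and the unselective new C11 centre is erased in step 9.

**Step 9**
Reactants: 13 methyl (14S)-11-carboxy-14,15-(isopropylidenedioxy)labda-8(17),13(16)-dien-19-oate
Product: 15 methyl (14S)-14,15-(isopropylidenedioxy)labda-8(17),13(16)-dien-19-oate, via Barton ester 14 (not isolated)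
Conditions: N-hydroxypyridine-2-thione, DCC, CH2Cl2, dark, 0 °C → rt; then t-BuSH (10 equiv), hν (W lamp), 20 °C
Reagents that add atoms: none
Why: Barton reductive decarboxylation removes the carboxyl and with it the only uncontrolled centre, because the thiol should quench the secondary C11 radical faster than it can rearrange.

**Step 10**
Reactants: 15 methyl (14S)-14,15-(isopropylidenedioxy)labda-8(17),13(16)-dien-19-oate
Product: 16 methyl (4S,5R,9S,10R,14S)-14,15-dihydroxylabda-8(17),13(16)-dien-19-oate (CNP0185041.1)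
Conditions: AcOH/THF/H2O (3:1:1), 40 °C
Reagents that add atoms: none
Why: Mild acid-catalysed acetal hydrolysis frees the 14,15-diol without moving the exocyclic alkenes or touching any of the five stereocentres.

**Compound list**
1 | trans-communic acid, (4S,5R,9S,10R,12E)-labda-8(17),12,14-trien-19-oic acid | C=C/C(C)=C/C[C@H]1C(=C)CC[C@@H]2[C@]1(C)CCC[C@]2(C)C(=O)O | starting material
2 | methyl trans-communate, methyl (12E)-labda-8(17),12,14-trien-19-oate, ring configuration of 1 | C=C/C(C)=C/C[C@H]1C(=C)CC[C@@H]2[C@]1(C)CCC[C@]2(C)C(=O)OC | intermediate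
3 | side-chain ozonide of 2: 3-ethenyl-3-methyl-1,2,4-trioxolane carrying the C11 methylene of the decalin at its C5, diastereomer mixture, ring configuration of 1 | C=CC1(C)OOC(C[C@H]2C(=C)CC[C@@H]3[C@]2(C)CCC[C@]3(C)C(=O)OC)O1 | intermediate
4 | methyl 12-oxo-13,14,15,16-tetranorlabd-8(17)-en-19-oate, ring configuration of 1 | O=CC[C@H]1C(=C)CC[C@@H]2[C@]1(C)CCC[C@]2(C)C(=O)OC | intermediate
5 | 19-methyl hydrogen 13,14,15,16-tetranorlabd-8(17)-ene-12,19-dioate (free 12-acid), ring configuration of 1 | OC(=O)C[C@H]1C(=C)CC[C@@H]2[C@]1(C)CCC[C@]2(C)C(=O)OC | intermediate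
6 | (4S)-4-(2-hydroxyethyl)-2,2-dimethyl-1,3-dioxolane | OCC[C@H]1COC(C)(C)O1 | starting material
7 | [(4S)-2,2-dimethyl-1,3-dioxolan-4-yl]acetaldehyde | O=CC[C@H]1COC(C)(C)O1 | intermediate
8 | 2-[(4S)-2,2-dimethyl-1,3-dioxolan-4-yl]prop-2-enal | O=CC(=C)[C@H]1COC(C)(C)O1 | intermediate
9 | 2-[(4S)-2,2-dimethyl-1,3-dioxolan-4-yl]prop-2-en-1-ol | OCC(=C)[C@H]1COC(C)(C)O1 | intermediate
10 | 12-{2-[(4S)-2,2-dimethyl-1,3-dioxolan-4-yl]prop-2-en-1-yl} 19-methyl 13,14,15,16-tetranorlabd-8(17)-ene-12,19-dioate, ring configuration of 1 | C=C(COC(=O)C[C@H]1C(=C)CC[C@@H]2[C@]1(C)CCC[C@]2(C)C(=O)OC)[C@H]1COC(C)(C)O1 | intermediate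
11 | trimethylsilyl ketene acetal of 10 (C11=C12, geometry not defined) | C=C(COC(O[Si](C)(C)C)=C[C@H]1C(=C)CC[C@@H]2[C@]1(C)CCC[C@]2(C)C(=O)OC)[C@H]1COC(C)(C)O1 | intermediate
12 | trimethylsilyl ester of 13 (C11 epimer mixture) | C=C(CC(C(=O)O[Si](C)(C)C)[C@H]1C(=C)CC[C@@H]2[C@]1(C)CCC[C@]2(C)C(=O)OC)[C@H]1COC(C)(C)O1 | intermediate
13 | methyl (14S)-11-carboxy-14,15-(isopropylidenedioxy)labda-8(17),13(16)-dien-19-oate, C11 epimer mixture, ring configuration of 1 | C=C(CC(C(=O)O)[C@H]1C(=C)CC[C@@H]2[C@]1(C)CCC[C@]2(C)C(=O)OC)[C@H]1COC(C)(C)O1 | intermediate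
14 | Barton ester of 13, 2-thioxopyridin-1(2H)-yl ester of the C11 carboxyl (C11 epimer mixture) | C=C(CC(C(=O)ON1C=CC=CC1=S)[C@H]1C(=C)CC[C@@H]2[C@]1(C)CCC[C@]2(C)C(=O)OC)[C@H]1COC(C)(C)O1 | intermediate
15 | methyl (14S)-14,15-(isopropylidenedioxy)labda-8(17),13(16)-dien-19-oate, ring configuration of 1 | C=C(CC[C@H]1C(=C)CC[C@@H]2[C@]1(C)CCC[C@]2(C)C(=O)OC)[C@H]1COC(C)(C)O1 | intermediate
16 | methyl (4S,5R,9S,10R,14S)-14,15-dihydroxylabda-8(17),13(16)-dien-19-oate | C=C(CC[C@H]1C(=C)CC[C@@H]2[C@]1(C)CCC[C@]2(C)C(=O)OC)[C@H](O)CO | target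

**Step count**
Total steps: 10. Longest linear sequence: 7 (steps 1, 2, 3, 7, 8, 9, 10).

**Steps most likely to fail and fallbacks**

Step 2 (ozonolysis). The risk is over-oxidation of the exocyclic Δ8(17) bond or attack at the terminal vinyl group. The fallback sets out from 2 and gives up selectivity. Exhaustive ozonolysis (excess O3, CH2Cl2/MeOH, −78 °C; Me2S) gives the keto aldehyde methyl 8,12-dioxo-13,14,15,16,17-pentanorlabdan-19-oate F1. Pinnick oxidation then gives the keto acid 19-methyl hydrogen 8-oxo-13,14,15,16,17-pentanorlabdane-12,19-dioate F2. Wittig methylenation of F2 as its carboxylate (Ph3P=CH2, 3.5 equiv, THF, 0 °C → reflux) rebuilds the exocyclic methylene; C9 is α to the ketone and keeps its favoured equatorial side chain. The fallback comes back to the route at 5.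

Step 8 (Ireland–Claisen). The risk is slow enolisation of the β-branched ester or ketene loss before silylation. The fallback sets out from 5 and 9 and replaces the rearrangement by an intermolecular enolate alkylation. Alcohol 9 is converted (CBr4, PPh3, 2,6-lutidine, CH2Cl2, 0 °C) into the allylic bromide (4S)-4-(3-bromoprop-1-en-2-yl)-2,2-dimethyl-1,3-dioxolane F3. The dianion of acid 5 (LDA 2.2 equiv, THF/DMPU, −78 → 0 °C) is then C-alkylated with F3. Because the allyl unit is 2-substituted, direct SN2 gives the same constitution as the [3,3] shift. The fallback comes back at 13.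

Step 9 (Barton decarboxylation). The risks are homoallyl rearrangement of the C11 radical (both alkenes are β,γ to it) and thiol–ene addition to the 1,1-disubstituted alkenes. The fallback sets out from 4 and keeps C12, so no decarboxylation is needed. Aldehyde 4 is reduced (NaBH4, MeOH, 0 °C) to methyl 12-hydroxy-13,14,15,16-tetranorlabd-8(17)-en-19-oate F4 and converted (I2, PPh3, imidazole) into methyl 12-iodo-13,14,15,16-tetranorlabd-8(17)-en-19-oate F5. Magnesium in THF gives the Grignard reagent methyl 12-(iodomagnesio)-13,14,15,16-tetranorlabd-8(17)-en-19-oate F6; the neopentyl-type axial C19 ester is too hindered to react. F6 is added at 0 °C to the Weinreb amide (4R)-N-methoxy-N,2,2-trimethyl-1,3-dioxolane-4-carboxamide F7, made from commercial methyl (R)-2,2-dimethyl-1,3-dioxolane-4-carboxylate with MeNHOMe·HCl and i-PrMgCl. This gives the ketone methyl (14R)-14,15-(isopropylidenedioxy)-13-oxo-16-norlabd-8(17)-en-19-oate F8. Methylenation of F8 with salt-free Ph3P=CH2 (THF, −78 → 0 °C) comes back to the route at 15.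

**Further compounds**
F1 | step 2 | methyl 8,12-dioxo-13,14,15,16,17-pentanorlabdan-19-oate, ring configuration of 1 | O=CC[C@H]1C(=O)CC[C@@H]2[C@]1(C)CCC[C@]2(C)C(=O)OC
F2 | step 2 | 19-methyl hydrogen 8-oxo-13,14,15,16,17-pentanorlabdane-12,19-dioate, ring configuration of 1 | OC(=O)C[C@H]1C(=O)CC[C@@H]2[C@]1(C)CCC[C@]2(C)C(=O)OC
F3 | step 8 | (4S)-4-(3-bromoprop-1-en-2-yl)-2,2-dimethyl-1,3-dioxolane | BrCC(=C)[C@H]1COC(C)(C)O1
F4 | step 9 | methyl 12-hydroxy-13,14,15,16-tetranorlabd-8(17)-en-19-oate, ring configuration of 1 | OCC[C@H]1C(=C)CC[C@@H]2[C@]1(C)CCC[C@]2(C)C(=O)OC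
F5 | step 9 | methyl 12-iodo-13,14,15,16-tetranorlabd-8(17)-en-19-oate, ring configuration of 1 | ICC[C@H]1C(=C)CC[C@@H]2[C@]1(C)CCC[C@]2(C)C(=O)OC
F6 | step 9 | methyl 12-(iodomagnesio)-13,14,15,16-tetranorlabd-8(17)-en-19-oate, ring configuration of 1 | I[Mg]CC[C@H]1C(=C)CC[C@@H]2[C@]1(C)CCC[C@]2(C)C(=O)OC
F7 | step 9 | (4R)-N-methoxy-N,2,2-trimethyl-1,3-dioxolane-4-carboxamide | CON(C)C(=O)[C@H]1COC(C)(C)O1
F8 | step 9 | methyl (14R)-14,15-(isopropylidenedioxy)-13-oxo-16-norlabd-8(17)-en-19-oate, ring configuration of 1 | O=C(CC[C@H]1C(=C)CC[C@@H]2[C@]1(C)CCC[C@]2(C)C(=O)OC)[C@H]1COC(C)(C)O1
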